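The runs were computed from invented constants; scatter was added.

If E makes Z and E with Z then makes X, the end of a flask can be reckoned from the conversion u of E and one number read from the runs.

| setting | south-west | west | north | dawn | midnight |
|---|---|---|---|---|---|
| E | 0.050 M | 0.050 M | 0.10 M | 0.050 M | 0.050 M |
| Q | 0.12 mM | 0.19 mM | 0.25 mM | 0.25 mM | 0.25 mM |
| temperature | 10 °C | 29 °C | 10 °C | 25 °C | 33 °C |
| remark | run made earlier | run made earlier | run made earlier |  |  |
| time |  |  |  | 40 min | 40 min |

| run | time / min | E / % | Z / % | X / % |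
|---|---|---|---|---|
| south-west | 4.00 | 94.2 | 5.4 | 0 |
| south-west | 12.0 | 85.5 | 13.1 | 0.7 |
| south-west | 25.0 | 72.9 | 24.9 | 4.0 |
| south-west | 30.0 | 66.2 | 28.6 | 5.1 |
| south-west | 50.0 | 51.1 | 38.8 | 10.1 |
| south-west | 60.0 | 44.3 | 42.6 | 12.7 |
| south-west | 80.0 | 33.4 | 48.8 | 18.3 |
| west | 2.00 | 87.5 | 13.2 | 1.2 |
| west | 6.00 | 65.2 | 29.8 | 4.1 |
| west | 12.0 | 41.9 | 45.4 | 12.1 |
| west | 15.0 | 33.7 | 51.1 | 15.8 |
| west | 25.0 | 16.6 | 58.9 | 23.5 |
| west | 30.0 | 12.3 | 61.4 | 26.2 |
| west | 40.0 | 6.6 | 62.8 | 30.3 |
| north | 8.00 | 84.9 | 13.1 | 1.5 |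
| north | 20.0 | 66.9 | 26.1 | 6.3 |
| north | 40.0 | 43.7 | 40.3 | 16.6 |
| north | 60.0 | 28.0 | 47.7 | 24.7 |
| north | 80.0 | 18.6 | 51.1 | 31.6 |

(scatter of a reading: 0.5 percentage points)

- percent here means E units held: one X counts as two
- the earlier runs were read with a standard deviation of 0.5 percentage points

* which of these there is most of at the end, counted by the E in it, dawn (X / Z / E)
* which of these there is most of at the end, counted by the E in it, midnight (X / Z / E)
* the largest of these amounts at the end, in percent of the E charged, dawn
* the largest of these amounts at the end, in percent of the E charged, midnight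

My own reckoning builds the flask one process at a time, in decades.

1. Main step only. E goes to Z, pseudo-first-order in E, with a constant taken proportional to √cQ. The last readings give 0.0137 /min for south-west and 0.0680 /min for west. With √cQ divided out, the constant rises by 0.595 decades between their temperatures. Interpolating in decades gives 0.0584 /min for dawn, so u is 90.3% there. Extrapolating gives 98.4% for midnight. Z then equals u.

2. Add the drain. Let x and z be the parts of the charged E held as X and Z, so that x + z = u, and let D be x divided by the square of z. At nearly equal z, south-west reads 0.768 and north 1.09, a shift of 0.150 decades. Scaling D as cE/√cQ predicts 0.142. West reads 0.605, a shift of −0.104 against −0.0998 from cQ, so this pair of readings is reckoned with no temperature term. Scaled to dawn, west gives 0.527, and solving Dz² + z = u gives 66.8%.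

3. Add the rest. Q decays, so the same scaling makes D climb along a run, and west reads 0.695 at 30.0 min. That reading sits near dawn's conversion, so the drain number for dawn, a selectivity factor, is 0.606, and dawn's z is 64.9%. This exceeds its x of 25.4%. Midnight takes west's last reading, 0.670, and gives 67.7%.

The forecast names Z at dawn with 63.5% and Z at midnight with 65.5%, noting “Midnight is an extrapolation, so its range is wider.”

The flask gives Z at dawn with 66.1%, and Z at midnight with 67.2%.

    2 L → G (k = 7.00 × 10⁶ /M/s, Ea = 18.0 kJ/mol)
    Q → 2 J (k = 3.40 × 10⁻⁴ /s, Ea = 82.0 kJ/mol)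
    E + Z → X (k = 0.00760 /M/s, Ea = 56.0 kJ/mol)
    E + J → L + Z (k = 2.70 × 10⁵ /M/s, Ea = 25.0 kJ/mol)
    E + L → Z + L, rate k5*[L]*[E] (k = 9000 /M/s, Ea = 24.0 kJ/mol)
    (constants at 25 °C)

Dawn's own x and z give D = 0.573, against the 0.606 carried from west. D weighs the use of Z by E against the making of Z by L. The pairing of L into G is the main reason that dawn's Z stands at 66.1%: with that step struck out, Z reaches 99.3%.

A neighbour flask is dawn with cQ at 6.3 × 10⁻⁵ M. Its D scales to 1.21 and its u to 69.0%, so z comes to 44.8%. The computed neighbour flask holds 44.7% of Z, with 28% of E left.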